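## Retrosynthetic overview

1. Target 17 ⇐ 16 (loss of four silyl groups, γ-lactone closure) ⇐ 15 by the key bond: the C–C bond between the two oxygen-bearing quaternary carbons shared by cyclopentane ring C and the lactone, made by a hydrogen-atom-transfer-initiated 5-exo radical cyclisation.
2. Enabling feature: in the bicyclo[3.2.1]octane core, C2 and the one-carbon bridge C8 are 1,3-syn on six-membered ring B (C1–C5 plus C8). The 1-silyloxyvinyl group on C8 and the β-silyloxy enoate on C2 therefore face each other, and radical carbon and acceptor carbon are the ends of the five-atom chain C–C8–C1–C2–C.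
3. 15 ⇐ 14 ⇐ 13 ⇐ 12: an anionic acyl relay turns the bicyclo[2.2.2]octane cycloadduct into the bicyclo[3.2.1]octane (ring A) and moves the methylmalonyl unit from C1 to C2.
4. 12 ⇐ Diels–Alder reaction of (S)-sorbicillinol 11 with keto lactone 10. 11 comes from enantioselective dearomatisation of sorbicillin 3 (the only stereocentre set by catalysis; all others are relayed). 10 is an isomer of sorbicillinol with a ring oxygen between the two carbons joined in step 9, made from 2, 4 and 5.
5. Ring order: ring B (arene carbons) → bicyclo[2.2.2]octane (cycloaddition) → ring A (rearrangement to bicyclo[3.2.1]octane) → ring C (key step) → γ-lactone.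

Key step: step 9

Assumption: step 5 is written for the aryl iodide enantiomer that delivers the (S)-quinol, and 1, 2, 4 and 5 are taken as commercial.

Locants: "sorboyl" means (2E,4E)-hexa-2,4-dienoyl. For 13–17 the core is numbered as bicyclo[3.2.1]octane: C1 bridgehead bearing the sorboyl group, C2 (methyl), C3 (C=O), C4 (enol ylidene), C5 bridgehead CH, C6 (C(OH)CH3), C7 (C=O), C8 one-carbon bridge.

## Route

Step 1
Reactants: 1 2,4-dimethylbenzene-1,3-diol; 2 sorbic acid
Product: 3 sorbicillin
Conditions: BF3·OEt2, 120 °C
Reagents that add atoms: none
Why: Friedel–Crafts acylation of the resorcinol with the free acid at the only open position that is ortho and para to the two hydroxyl groups.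

Step 2
Reactants: 4 methyl 2-methyl-3-oxobutanoate; 5 1,1-dimethoxypropan-2-ol (racemic)
Product: 6 1,1-dimethoxypropan-2-yl 2-methyl-3-oxobutanoate
Conditions: DMAP (0.2 equiv), toluene, 110 °C, 4 Å MS
Reagents that add atoms: none
Why: Amine-catalysed transesterification of a β-keto ester, driven by removal of methanol; the acetal survives the neutral conditions and the two stereocentres are not controlled because both are erased later.

Step 3
Reactants: 6 1,1-dimethoxypropan-2-yl 2-methyl-3-oxobutanoate; 2 sorbic acid
Product: 8 1,1-dimethoxypropan-2-yl (6E,8E)-2-methyl-3,5-dioxodeca-6,8-dienoate, via 1-sorboylimidazole 7 (not isolated)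
Conditions: 2, CDI, THF, 23 °C; separately 6, LDA (3.2 equiv), THF, −78 °C; combine, −78 → 0 °C; aq. NH4Cl
Reagents that add atoms: none
Why: Claisen-type γ-acylation of a β-keto ester dianion with an N-acylimidazole, which should react by 1,2-addition at the terminal, more nucleophilic carbanion.

Step 4
Reactants: 8 1,1-dimethoxypropan-2-yl (6E,8E)-2-methyl-3,5-dioxodeca-6,8-dienoate
Product: 10 3,7-dimethyl-5-sorboyloxepine-2,4(3H,7H)-dione, via keto aldehyde 9 (not isolated)
Conditions: TFA/H2O (9:1), CH2Cl2, 0 °C; then piperidinium acetate (0.2 equiv), 4 Å MS, CH2Cl2 (0.005 M), 23 °C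
Reagents that add atoms: none
Why: Acetal hydrolysis and intramolecular Knoevenagel condensation of the 1,3-diketone methylene with the aldehyde; the competing aldol addition at the tertiary keto ester carbon cannot dehydrate and should revert, so loss of water funnels the material to the seven-membered alkylidene keto lactone.

Step 5
Reactants: 3 sorbicillin; 10 3,7-dimethyl-5-sorboyloxepine-2,4(3H,7H)-dione
Product: 12 lactone-fused bicyclo[2.2.2]octane cycloadduct, via (S)-sorbicillinol 11 (not isolated)
Conditions: C2-symmetric 2,2'-[(2-iodo-1,3-phenylene)bis(oxy)]bis[N-(2,4,6-trimethylphenyl)propanamide] (10 mol%, one enantiomer, chosen for the (S)-quinol), mCPBA (1.1 equiv), H2O (5 equiv), CH2Cl2/(CF3)2CHOH, −20 °C; then 10 (3 equiv), pyridine (1 equiv), 23 °C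
Reagents that add atoms: water, O
Why: Enantioselective hydroxylative phenol dearomatisation by a chiral trivalent iodine species (water attacks the methyl-bearing carbon ortho to the free phenol) should set the (S)-carbinol, and the ortho-quinol then undergoes a Diels–Alder reaction with cyclic enone 10 in the sense known for cyclodimerisation of such quinols (acyl-bearing dienophile carbon to the methyl-bearing diene terminus, approach syn to the hydroxyl group, lactone ring endo), which relays the carbinol configuration to the four new ring stereocentres.

Step 6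
Reactants: 12 lactone-fused bicyclo[2.2.2]octane cycloadduct
Product: 13 bicyclo[3.2.1]octane hydroxy keto ester
Conditions: NaOMe (2.5 equiv), THF/MeOH (4:1), −20 → 23 °C; aq. NH4Cl
Reagents that add atoms: sodium methoxide, [Na+].[O-]C
Why: Proposed new method: methoxide should open the lactone, the freed secondary alkoxide attacks the cis ring ketone on the neighbouring quaternary carbon (retro-Claisen acyl transfer to oxygen), the released dienolate adds to the bridge ketone on the adjacent bridgehead and the cyclopropanolate reopens (anionic 1,2-acyl shift, bicyclo[2.2.2]octane to bicyclo[3.2.1]octane, which makes C1 a bridgehead), and the new C2 enolate is acylated through a six-membered transition state by the ester parked on the C8 side chain (Claisen), which places the keto ester arm on C2 syn to C8 and is driven by formation of the β-keto ester enolate; the closest known reaction type is the retro-Claisen/Claisen acyl migration of non-enolisable 1,3-dicarbonyl compounds, but the relay as a whole is untested.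

Step 7
Reactants: 13 bicyclo[3.2.1]octane hydroxy keto ester
Product: 14 bicyclo[3.2.1]octane methyl ketone keto ester
Conditions: Dess–Martin periodinane (1.5 equiv), NaHCO3, CH2Cl2, 0 → 23 °C
Reagents that add atoms: none
Why: Dess–Martin oxidation of the only secondary alcohol gives the methyl ketone and removes the uncontrolled carbinol centre; tertiary alcohols and the chelated enol should be untouched.

Step 8
Reactants: 14 bicyclo[3.2.1]octane methyl ketone keto ester
Product: 15 tetrakis(silyl) ether with 1-silyloxyvinyl group on C8
Conditions: TBSOTf (6 equiv), Et3N (10 equiv), CH2Cl2, −78 → 0 °C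
Reagents that add atoms: tert-butyldimethylsilyl trifluoromethanesulfonate, CC(C)(C)[Si](C)(C)OS(=O)(=O)C(F)(F)F
Why: Soft enolisation and O-silylation: the methyl ketone should enolise toward the methyl group (the alternative enol ether would be a tetrasubstituted alkene exocyclic to the hindered bridge carbon), the β-keto ester gives the (Z)-β-silyloxy enoate, and the enol and the tertiary hydroxyl group are capped.

Step 9
Reactants: 15 tetrakis(silyl) ether with 1-silyloxyvinyl group on C8
Product: 16 cyclised tetrakis(silyl) ether (ring C closed)
Conditions: Fe(acac)3 (0.3 equiv), PhSiH3 (3 equiv), THF/EtOH (4:1), 40 °C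
Reagents that add atoms: none
Why: Proposed new method: An iron hydride formed from Fe(acac)3 and PhSiH3 should transfer a hydrogen atom to the CH2 terminus of the electron-rich 1,1-disubstituted silyl enol ether on C8, and the tertiary α-silyloxy radical (a ketyl equivalent made without a reducing metal) should add to the β-carbon of the β-silyloxy enoate on C2; the α-ester radical is then reduced by divalent iron and the enolate protonated by ethanol, which returns the iron to the cycle. The closest known reaction type is the iron-catalysed hydrogen-atom-transfer reductive coupling of heteroatom-substituted donor olefins with acrylate-type acceptors (radical conjugate addition of Giese type), which has not been used to join two fully substituted, oxygen-bearing carbons. Ring C closes by a 5-exo-trig radical cyclisation, radical and acceptor carbons being held close by the 1,3-syn relationship of C2 and C8 on ring B. The acceptor carbon is attacked on the only face turned toward C8 with its C(CH3)CO2CH3 terminus pointing away from the sorboyl group on C1; the radical carbon reacts with its silyloxy group anti to the silyloxy group of the acceptor across the forming bond (smaller dipole and less strain than with the methyl group over ring B); and the enolate carbon is protonated on the face remote from the new silyloxy-bearing quaternary carbon. The step needs hydrogen-atom transfer to the 1-silyloxyvinyl group in the presence of six other C=C bonds, secured because these are 1,2-disubstituted and electron-poor (sorbyl chains) or tetrasubstituted (enol ethers), and 5-exo closure in preference to 6-endo addition to the neighbouring dienone, secured by the proximity described and by the captodative product radical.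

Step 10
Reactants: 16 cyclised tetrakis(silyl) ether (ring C closed)
Product: 17 target CNP0231466.1
Conditions: HF·pyridine, THF/pyridine, 0 → 40 °C
Reagents that add atoms: none
Why: Fluoride-mediated cleavage of the four silyl groups frees the tertiary alcohol that is cis to the propanoate arm, and acid-promoted lactonisation with loss of methanol should close the cis-fused γ-lactone without touching any stereocentre.

## Compound list

1 | 2,4-dimethylbenzene-1,3-diol | Cc1ccc(O)c(C)c1O | starting material
2 | sorbic acid, (2E,4E)-hexa-2,4-dienoic acid | C/C=C/C=C/C(=O)O | starting material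
3 | sorbicillin, (2E,4E)-1-(2,4-dihydroxy-3,5-dimethylphenyl)hexa-2,4-dien-1-one | C/C=C/C=C/C(=O)c1cc(C)c(O)c(C)c1O | intermediate
4 | methyl 2-methyl-3-oxobutanoate | CC(=O)C(C)C(=O)OC | starting material
5 | 1,1-dimethoxypropan-2-ol (racemic) | CC(O)C(OC)OC | starting material
6 | 1,1-dimethoxypropan-2-yl 2-methyl-3-oxobutanoate (both stereocentres uncontrolled) | CC(=O)C(C)C(=O)OC(C)C(OC)OC | intermediate
7 | 1-sorboylimidazole, (2E,4E)-1-(1H-imidazol-1-yl)hexa-2,4-dien-1-one | C/C=C/C=C/C(=O)n1ccnc1 | intermediate
8 | 1,1-dimethoxypropan-2-yl (6E,8E)-2-methyl-3,5-dioxodeca-6,8-dienoate | C/C=C/C=C/C(=O)CC(=O)C(C)C(=O)OC(C)C(OC)OC | intermediate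
9 | keto aldehyde, 1-oxopropan-2-yl (6E,8E)-2-methyl-3,5-dioxodeca-6,8-dienoate | C/C=C/C=C/C(=O)CC(=O)C(C)C(=O)OC(C)C=O | intermediate
10 | 5-[(2E,4E)-hexa-2,4-dienoyl]-3,7-dimethyloxepine-2,4(3H,7H)-dione (C3 and C7 uncontrolled) | C/C=C/C=C/C(=O)C1=CC(C)OC(=O)C(C)C1=O | intermediate
11 | (S)-sorbicillinol, (6S)-4-[(2E,4E)-hexa-2,4-dienoyl]-3,6-dihydroxy-2,6-dimethylcyclohexa-2,4-dien-1-one | C/C=C/C=C/C(=O)C1=C[C@](C)(O)C(=O)C(C)=C1O | intermediate
12 | cycloadduct: 8-sorboyl-5-[(Z)-1-hydroxy-(2E,4E)-hexa-2,4-dienylidene]-3-hydroxy-1,3-dimethylbicyclo[2.2.2]octane-2,6-dione with C8 and C7 joined by –C(=O)–CH(CH3)–C(=O)–O–CH(CH3)– (ketone end on C8); 3-OH syn to the C7–C8 bridge, lactone ring syn to the C5–C6 bridge, sorboyl syn to the C2–C3 bridge; the two lactone CH(CH3) centres uncontrolled | C/C=C/C=C/C(=O)[C@]12C(=O)C(C)C(=O)OC(C)[C@H]1[C@H]3\C(=C(O)/C=C/C=C/C)C(=O)[C@]2(C)C(=O)[C@@]3(C)O | intermediate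
13 | methyl 2-methyl-3-oxo-3-(bicyclo[3.2.1]oct-2-yl)propanoate; bicycle: 1-sorboyl, 2-methyl, 3,7-dioxo, 4-[(Z)-1-hydroxy-(2E,4E)-hexa-2,4-dienylidene], 6-hydroxy-6-methyl (OH syn to C8), 8-(1-hydroxyethyl) (syn to the C2–C4 bridge); keto ester arm on C2 syn to C8; carbinol and malonyl CH centres uncontrolled | C/C=C/C=C/C(=O)[C@]12C(=O)[C@@](C)(O)[C@@H]([C@@H]2C(C)O)\C(=C(O)/C=C/C=C/C)C(=O)[C@@]1(C)C(=O)C(C)C(=O)OC | intermediate
14 | as 13 but with 8-acetyl in place of 8-(1-hydroxyethyl) | C/C=C/C=C/C(=O)[C@]12C(=O)[C@@](C)(O)[C@@H]([C@@H]2C(C)=O)\C(=C(O)/C=C/C=C/C)C(=O)[C@@]1(C)C(=O)C(C)C(=O)OC | intermediate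
15 | tetrakis(tert-butyldimethylsilyl) derivative of 14: 6-OTBS, enol OTBS on the C4 ylidene, 8-[1-(TBSO)vinyl], and on C2 the (Z)-1-(TBSO)-3-methoxy-2-methyl-3-oxoprop-1-enyl group | C/C=C/C=C/C(=O)[C@]12C(=O)[C@@](C)(O[Si](C)(C)C(C)(C)C)[C@@H]([C@@H]2C(=C)O[Si](C)(C)C(C)(C)C)\C(=C(O[Si](C)(C)C(C)(C)C)/C=C/C=C/C)C(=O)[C@@]1(C)/C(O[Si](C)(C)C(C)(C)C)=C(\C)C(=O)OC | intermediate
16 | cyclised product: cyclopentane ring C made of C1, C2, C8 and two new adjacent quaternary carbons, the one on C2 bearing OTBS and the CH(CH3)CO2CH3 arm, the one on C8 bearing OTBS and CH3; the two OTBS groups trans on ring C, the C8-side OTBS cis to the propanoate arm; other groups as in 15 | C/C=C/C=C/C(=O)[C@]12C(=O)[C@@](C)(O[Si](C)(C)C(C)(C)C)[C@@H]3\C(=C(O[Si](C)(C)C(C)(C)C)/C=C/C=C/C)C(=O)[C@@]1(C)[C@@](O[Si](C)(C)C(C)(C)C)([C@@H](C)C(=O)OC)[C@@](C)(O[Si](C)(C)C(C)(C)C)[C@@H]32 | intermediate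
17 | target CNP0231466.1: cis-fused γ-lactone on ring C of the 1-sorboyl-bicyclo[3.2.1]octane-3,7-dione | C/C=C/C=C/C(=O)[C@]12C(=O)[C@@](C)(O)[C@@H]3\C(=C(O)/C=C/C=C/C)C(=O)[C@@]1(C)[C@@]1(O)[C@@H](C)C(=O)O[C@@]1(C)[C@@H]32 | target

## Step count and risks

Total step count: 10. Longest linear sequence: 9 steps (4 and 5 to 17, steps 2–10).

The three steps most likely to fail are step 9, step 6 and step 5.

**Step 9 (labelled, key step).** Hydrogen-atom transfer may go to a sorbyl alkene or a silyl dienol ether instead of the 1-silyloxyvinyl group. The radical may add 6-endo to the neighbouring dienone. Bond formation between two fully substituted carbons may be too slow. The silyloxy carbon from the acetyl group or the methyl-bearing carbon may form with the wrong configuration. The fallback uses known chemistry and sets out from methyl ketone 14. SmI2 in THF/MeOH at −78 °C (chelation-controlled intramolecular pinacol coupling of a β-keto ester with a ketone) would give the cis-diol ester F1. Heating F1 with camphorsulfonic acid in toluene would ionise the tertiary carbinol derived from the acetyl group; capture of the cation by the ester carbonyl on the face of the propanoate arm would close the cis-fused lactone with inversion at that carbon and loss of methanol. The fallback comes back to the route at target 17.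

**Step 6 (labelled).** The dienolate may be protonated without adding to the bridge ketone, so that the skeleton does not rearrange. Methoxide may cleave a sorboyl group by retro-Claisen reaction, or the tertiary alkoxide may take over the sorboyl group. The fallback uses known chemistry and sets out from cycloadduct 12. NaOMe in MeOH at 50 °C would effect lactone methanolysis, alkoxide acyl transfer and retro-Claisen opening of the non-enolisable 1,3-diketone between the methyl-bearing bridgehead and the bridge ketone, giving the monocyclic seco-diester F2. KOt-Bu in THF would then close ring A by Dieckmann condensation and transfer the methylmalonyl unit to C2 by intramolecular Claisen acylation, with loss of methanol. The fallback comes back to the route at 13.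

**Step 5.** The hydroxylation may show low enantioselectivity or attack the other methyl-bearing carbon, cyclodimerisation of the quinol may outrun the cross cycloaddition, and the lactone ring may add exo. The fallback sets out from sorbicillin 3. Pb(OAc)4 in acetic acid (Wessely acetoxylation) would give the racemic quinol acetate, and separation on a chiral stationary phase would give (S)-sorbicillinol acetate F3. Hydrolysis of F3 with HCl in THF/H2O followed by neutralisation in the presence of 10 would release 11 slowly and give the same cycloaddition. The fallback comes back to the route at 12.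

Further compounds
F1 | step 9 | cis-diol ester: ring C closed, both new carbinols free and cis, methyl ester retained (propanoate CH uncontrolled) | C/C=C/C=C/C(=O)[C@]12C(=O)[C@@](C)(O)[C@@H]3\C(=C(O)/C=C/C=C/C)C(=O)[C@@]1(C)[C@@](O)(C(C)C(=O)OC)[C@](C)(O)[C@@H]32
F2 | step 6 | monocyclic seco-diester: cyclohexane-1,3-dione (ring B) bearing sorboyl, the C(OH)(CH3)CO2CH3 arm and the CH(CH3)O–C(=O)CH(CH3)CO2CH3 arm (epimerisable centres uncontrolled) | C/C=C/C=C/C(=O)C1C(C)C(=O)/C(=C(O)/C=C/C=C/C)[C@@H]([C@](C)(O)C(=O)OC)[C@@H]1C(C)OC(=O)C(C)C(=O)OC
F3 | step 5 | (S)-sorbicillinol acetate | C/C=C/C=C/C(=O)C1=C[C@](C)(OC(C)=O)C(=O)C(C)=C1O
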